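The ratio of substrate to coupling partner in oak and cedar, 0.400, opens the ledger: substrate is the smaller charge, so it is the limiting reagent, and each of its moles has to be traced.

| flask | substrate | coupling partner | free catalyst | temperature | remark | time |
|---|---|---|---|---|---|---|
| winter | 0.80 M (fed, over 5.0 min) | 2 M | 1.6 mM | −20 °C | run made earlier; the fed solution adds 0.20 times the starting volume |  |
| oak | 0.80 M (fed, over 5.0 min) | 2.00 M | 0.80 mM |  | at −20 °C until 5.0 min, from then on at 40 °C; the fed solution adds 0.20 times the starting volume | 50 min |
| cedar | 0.80 M (fed, over 5.0 min) | 2.00 M | 0.80 mM |  | at 40 °C throughout; the fed solution adds 0.20 times the starting volume | 200 min |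

winter run (percent of the substrate charged)

| time / min | target / % | isomer of the product / % | substrate / % |
|---|---|---|---|
| 0.417 | 1 | 0 | 9 |
| 1.00 | 3 | 1 | 17 |
| 2.00 | 8 | 1 | 30 |
| 5.00 | 30 | 11 | 59 |

(scatter of a reading: 1.5 percentage points)

- charges are per starting volume, the dose included; the dosed solution carries all of it
- the numbers in the tables scatter with a standard deviation of 1.5 percentage points
- the earlier runs do not show what temperature does; that part of a forecast is a guess
- percentages count the whole charge, also what has not yet gone in
- no earlier run changes the charge of free catalyst; that part of a forecast is a guess

- the winner by share of target in all that became target or isomer of the product; "neither" if no more than 2 percentage points parts them (oak / cedar / neither)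
- share of target in all that became target or isomer of the product, oak
- share of target in all that became target or isomer of the product, cedar

At the end of the feed in the winter run, the ledger reads substrate 59 %, target 30 % and isomer 11 %, which sum to >99.9 %, so these entries close the books within the scatter. The entry to watch lies between target and isomer. In the winter run, isomer over target reads 0.125 at 2.00 min and 0.367 at 5.00 min, which suggests, weakly given the scatter, that target feeds isomer. From 2.00 min to 5.00 min, isomer gains 10 percentage points while target averages 19.0 %. Read as first order, that is 0.175 min⁻¹, a half-life of 3.95 min. Call this reading the isomer clock, the time in which target at −20 °C loses half of itself to isomer.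

This reckoning takes the clock to be untouched by the catalyst charge, which in oak is half the winter charge, and takes heating not to lengthen it; both are guesses. Oak then has 11.4 clocks at 40 °C and cedar 50.6, so the clock is shorter than the time oak spends at 40 °C and shorter than the time of cedar. So the trade between target and isomer should forget the path and end the same way at the shared final temperature, which is thermodynamic control. The reckoning therefore commits to equal shares and leaves their level open, since the winter run shows no balance at 40 °C.

The forecast instead named cedar, with 67 % for oak and 87 % for cedar, on the ground that “its concentration stays at a few percent and selectivity is high”.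

The flasks give neither: oak 93.1 %, cedar 93.1 %.

    substrate + catalyst intermediate A ⇌ catalyst intermediate B (K = 26.0 M⁻¹, k = 200 M⁻¹ min⁻¹, Ea = 48.0 kJ mol⁻¹, ΔH = −37.0 kJ mol⁻¹)
    target ⇌ isomer of the product (K = 1.80, k = 0.220 min⁻¹, Ea = 75.0 kJ mol⁻¹, ΔH = −35.0 kJ mol⁻¹)
    coupling partner + free catalyst → catalyst intermediate A (k = 7300 M⁻¹ min⁻¹, Ea = 38.0 kJ mol⁻¹)
    catalyst intermediate B ⇌ free catalyst + target (K = 0.470 M, k = 340 min⁻¹, Ea = 63.0 kJ mol⁻¹, ΔH = 14.0 kJ mol⁻¹)
    (constants at −20 °C)

In oak, the half-life of target by the forward step to isomer alone is 3.2 min at its first temperature, short against its 50 min, and at 25.0 min oak holds target 93.1 % and isomer 6.92 %, unchanged at 500 min. Oak read at 12 min, 7.00 min after the change of temperature, a span of 1.77 isomer clocks as read at −20 °C and not as they run at 40 °C, holds target 93.1 % and isomer 6.92 %, a share of 93.1 %.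

(All runs were computed from invented constants, noise included.)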